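**Plan**

1. Cuts (labdane numbering): C7=C8 of ring B (olefin metathesis); C9–C10 (Claisen shift from a temporary C1–O–CH2 allyl enol ether, so C1 carries a helper oxygen); the C1–O bond of that tether (C–O coupling), which divides the molecule into a ring A alkenyl iodide and a C8/C9/C11–C17 allylic alcohol; then C5–C6 (conjugate allylation), C4–C19 and C4–C18 (enolate alkylations) and C3–O (from an isopropenyl group).
2. Forward: ring A is built from (S)-carvone (steps 1–9) and the side chain from (R)-citronellic acid (steps 10–13); the two are joined through oxygen (step 14); one flask then makes C9–C10 and closes ring B at C7=C8 (step 15); the C1 oxygen is removed (step 16) and the oxygen functions are adjusted (steps 17–20).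
3. Enabling feature: ring B is a cyclohexene whose only double bond, C7=C8, lies between C6 (a CH2 on C5) and C9 (the methine that carries the side chain next to quaternary C10). An allyl group on C5 and an isopropenyl group on C9 map onto it, and a C9-isopropenyl/C10-quaternary pair is what a Claisen shift of a C1 enol ether delivers; its O–CH2 carbon then leaves as ethene.
4. Stereochemistry: C3 from (S)-carvone (carbon-to-oxygen migration with retention); C4 by alkylation anti to the C3 group; C5 by cuprate addition anti to the C3 oxygen; C10 by rearrangement anti to the C5 allyl group; C9 from the (Z)-olefin through a chair; C13 from (R)-citronellic acid.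

Key step: step 15

Remark: labdane numbering (C18 = C4 methyl, C19 = C4 CH2O, C20 = C10 methyl) is used for every intermediate, and 4-methoxybenzyl chloromethyl ether is assumed to be at hand (made from its methylthiomethyl ether and SO2Cl2).

**Route**

Step 1
Reactants: 1 (S)-(+)-carvone
Product: 2 trans-6-methylcarvone (methyl on C4 trans to the C3 isopropenyl group)
Conditions: LiN(iPr)2, THF, −78 °C; MeI, −78 → 0 °C
Reagents that add atoms: iodomethane, CI
Why: Kinetic alpha'-deprotonation and SN2 alkylation of the lithium enolate should give mainly the trans methyl compound, and this centre is flattened again in step 2 so the epimer ratio does not matter.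

Step 2
Reactants: 2 trans-6-methylcarvone
Product: 3 quaternary enone (C4 methyl cis and C4 CH2OPMB trans to the C3 isopropenyl group)
Conditions: LiN(iPr)2, THF, −78 °C; 4-MeOC6H4CH2OCH2Cl, −78 → −20 °C
Reagents that add atoms: 4-methoxybenzyl chloromethyl ether, COc1ccc(COCCl)cc1
Why: Enolate C-alkylation with a reactive alpha-chloro ether should occur on the face anti to the adjacent isopropenyl group, which sets quaternary C4 with C19 trans to the future C3 oxygen.

Step 3
Reactants: 3 quaternary enone
Product: 6 hydroxy enone, via methoxy hydroperoxide 4 (not isolated), via acetate 5 (not isolated)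
Conditions: O3, CH2Cl2/MeOH, −78 °C (Sudan red end point); Ac2O, Et3N, DMAP, 0 °C → rt; then K2CO3, MeOH, 0 °C
Reagents that add atoms: ozone, [O-][O+]=O (the C3 oxygen); methanol, CO (in intermediate 4 only)
Why: Ozone should cleave only the electron-rich 1,1-disubstituted olefin, and the Criegee rearrangement of the acetylated methoxy hydroperoxide moves C3 from carbon to oxygen with retention before methanolysis frees the alcohol; beta-elimination cannot occur because C4 is quaternary.

Step 4
Reactants: 6 hydroxy enone
Product: 7 silyl ether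
Conditions: tBuMe2SiOTf, 2,6-lutidine, CH2Cl2, −78 → 0 °C
Reagents that add atoms: tert-butyldimethylsilyl triflate, CC(C)(C)[Si](C)(C)OS(=O)(=O)C(F)(F)F
Why: Silylation of a hindered secondary alcohol with a silyl triflate gives an ether that is a poor beta-leaving group in the later enolate steps; no stereocentre is touched.

Step 5
Reactants: 7 silyl ether
Product: 8 epoxy ketone (C1–C10 epoxide expected anti to the C3 silyloxy group)
Conditions: H2O2 (30% aq.), NaOH (cat.), MeOH, 0 °C
Reagents that add atoms: hydrogen peroxide, OO
Why: Weitz–Scheffer nucleophilic epoxidation of the enone should proceed as for carvone, anti to the C3 substituent; both new centres (C1, C10) are destroyed again in steps 6 and 7.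

Step 6
Reactants: 8 epoxy ketone
Product: 9 allylic alcohol (C1–OH, C5=C10 olefin)
Conditions: N2H4·H2O, AcOH (cat.), MeOH, 0 → 40 °C
Reagents that add atoms: none
Why: Wharton transposition: the epoxy hydrazone should collapse with loss of N2 to the C5=C10 olefin and the C1 alcohol, whose configuration (kept from the epoxide) is of no consequence.

Step 7
Reactants: 9 allylic alcohol
Product: 10 transposed enone (C1 ketone, C10=C5 olefin)
Conditions: Dess–Martin periodinane, pyridine, CH2Cl2, rt
Reagents that add atoms: none
Why: Hypervalent-iodine oxidation of a secondary allylic alcohol under buffered conditions should spare the silyl and PMB ethers.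

Step 8
Reactants: 10 transposed enone
Product: 13 enol triflate, via silyl enol ether 11 (not isolated), via lithium enolate 12 (not isolated)
Conditions: allylMgBr, CuBr·SMe2, Me3SiCl, THF, −78 °C; volatiles removed; MeLi, THF, 0 °C; N-(5-chloropyridin-2-yl)triflimide, −78 °C → rt
Reagents that add atoms: allylmagnesium bromide, C=CC[Mg]Br; N-(5-chloropyridin-2-yl)triflimide, FC(F)(F)S(=O)(=O)N(c1ccc(Cl)cn1)S(=O)(=O)C(F)(F)F; chlorotrimethylsilane, C[Si](C)(C)Cl (in 11 only); methyllithium, [Li]C (lithium in 12 only)
Why: Silyl-chloride-accelerated conjugate addition of the allylcopper reagent should take place at C5 by axial attack anti to the C3 silyloxy group and the axial C4 methyl (as in additions to 5-substituted cyclohexenones), and the enolate is then trapped regiospecifically across C1–C10 as the triflate.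

Step 9
Reactants: 13 enol triflate
Product: 14 alkenyl iodide
Conditions: Ni(cod)2 (cat.), NaI, DMA/THF, rt
Reagents that add atoms: sodium iodide, [Na+].[I-]
Why: Nickel-catalysed triflate-to-halide exchange of enol triflates (oxidative addition, anion exchange, reductive elimination) should give the iodide needed for copper-catalysed etherification without moving the double bond.

Step 10
Reactants: 15 (R)-(+)-citronellic acid
Product: 16 tert-butyl (R)-citronellate
Conditions: Boc2O, DMAP (cat.), tBuOH, rt
Reagents that add atoms: di-tert-butyl dicarbonate, CC(C)(C)OC(=O)OC(=O)OC(C)(C)C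
Why: Esterification through the mixed carbonic anhydride is non-acidic and spares the trisubstituted olefin; the tert-butyl ester is chosen to resist iBu2AlH in step 13.

Step 11
Reactants: 16 tert-butyl (R)-citronellate
Product: 17 aldehyde ester
Conditions: O3, CH2Cl2, −78 °C; PPh3, −78 °C → rt
Reagents that add atoms: ozone, [O-][O+]=O
Why: Ozonolysis with reductive work-up cleaves the only olefin to the C9 aldehyde; C13 is remote and untouched.

Step 12
Reactants: 17 aldehyde ester
Product: 18 (Z)-enoate diester
Conditions: (CF3CH2O)2P(O)CH(CH3)CO2Me, KN(SiMe3)2, 18-crown-6, THF, −78 °C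
Reagents that add atoms: methyl 2-[bis(2,2,2-trifluoroethoxy)phosphoryl]propanoate, COC(=O)C(C)P(=O)(OCC(F)(F)F)OCC(F)(F)F
Why: Still–Gennari olefination with the electron-poor phosphonate under dissociating conditions should give the kinetic (Z)-trisubstituted enoate, which fixes the olefin geometry that later controls C9.

Step 13
Reactants: 18 (Z)-enoate diester
Product: 19 (Z)-allylic alcohol
Conditions: iBu2AlH, CH2Cl2, −78 °C; aq. potassium sodium tartrate (KNaC4H4O6)
Reagents that add atoms: none
Why: Hydride reduction of the conjugated methyl ester to the allylic alcohol at −78 °C should leave the hindered tert-butyl ester and the olefin geometry intact.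

Step 14
Reactants: 14 alkenyl iodide; 19 (Z)-allylic alcohol
Product: 20 allyl enol ether
Conditions: CuI (cat.), 3,4,7,8-tetramethyl-1,10-phenanthroline, Cs2CO3, toluene, 80 °C
Reagents that add atoms: none
Why: Ullmann-type copper-catalysed C–O coupling of an alkenyl iodide with a primary allylic alcohol should give the enol ether with the double bond fixed at C1=C10, and at 80 °C the sigmatropic shift of this tetrasubstituted enol ether should not yet set in.

Step 15
Reactants: 20 allyl enol ether
Product: 22 bicyclic ketone, via Claisen ketone 21 (not isolated)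
Conditions: toluene, 135 °C (degassed, sealed); then second-generation Hoveyda–Grubbs catalyst RuCl2(H2IMes)(=CH-C6H4-2-OiPr) (cat.), 80 °C, argon sparge
Reagents that add atoms: none
Why: Heating should trigger a Claisen ([3,3]-sigmatropic) shift through a chair transition state on the face of the C1=C10 enol ether anti to the C5 allyl group, which makes the C9–C10 bond and the C1 ketone 21; the ruthenium alkylidene added afterwards loads on the monosubstituted allyl terminus and closes ring B by ring-closing metathesis onto the isopropenyl group, forming C7=C8 and expelling as ethene the former O–CH2 tether carbon together with the allyl terminus. The closest known reaction types are the thermal Claisen rearrangement of ketone allyl enol ethers to alpha-quaternary ketones and the RCM of 1,7-dienes to trisubstituted cyclohexenes. Ring B closes as a six-membered carbocycle by olefin metathesis, and it can only be trans-fused because the C5 and C10 arms are trans on ring A. C10 is controlled by the resident C5 centre (bond formation anti to the allyl group, so the C10 methyl ends cis to C19), and C9 by the (Z)-olefin geometry relayed through the chair (side chain axial in the transition state, so H9 ends cis to H5); C7 and C8 are sp2 and C13 is untouched. The step needs chair-over-boat selectivity and chemoselective metathesis: the (Z)-geometry fixed in step 12 and the allylic strain that holds the C5 allyl group axial secure the first, and adding the catalyst only after the enol ether and the trisubstituted olefin have been consumed secures the second, since only one terminal and one 1,1-disubstituted olefin then remain.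

Step 16
Reactants: 22 bicyclic ketone
Product: 24 deoxygenated ester, via tosylhydrazone 23 (not isolated)
Conditions: TsNHNH2, AcOH (cat.), EtOH, 70 °C; concentrate; catecholborane, CHCl3, 0 °C → rt; NaOAc·3H2O, 60 °C
Reagents that add atoms: p-toluenesulfonohydrazide, Cc1ccc(cc1)S(=O)(=O)NN (in intermediate 23 only)
Why: Caglioti-type reductive deoxygenation (hydride addition to the tosylhydrazone, loss of sulfinate and N2 from the diazene) should turn the helper C1 carbonyl into CH2 without touching the ester, the ethers or the trisubstituted olefin.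

Step 17
Reactants: 24 deoxygenated ester
Product: 25 C3 alcohol
Conditions: Bu4NF, THF, 50 °C
Reagents that add atoms: none
Why: Fluoride-induced cleavage of the silyl ether should free only the C3 hydroxyl, since the tert-butyl ester and the PMB ether are inert to fluoride.

Step 18
Reactants: 25 C3 alcohol
Product: 26 C3 acetate
Conditions: Ac2O, DMAP, pyridine, rt → 40 °C
Reagents that add atoms: acetic anhydride, CC(=O)OC(C)=O
Why: DMAP-catalysed acylation of the hindered axial C3 alcohol occurs while C19 is still masked, so only O3 is acetylated.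

Step 19
Reactants: 26 C3 acetate
Product: 28 acid PMB ether, via trimethylsilyl ester 27 (not isolated)
Conditions: Me3SiOTf, 2,6-lutidine, CH2Cl2, 0 °C → rt; then pH 5 aqueous buffer
Reagents that add atoms: trimethylsilyl triflate, C[Si](C)(C)OS(=O)(=O)C(F)(F)F (in intermediate 27 only)
Why: Silyl triflate/lutidine cleavage of the tert-butyl ester (silyl ester formation with loss of 2-methylpropene, then hydrolysis) is non-protic, so the C7=C8 olefin should not migrate and the acetate and PMB ether should survive.

Step 20
Reactants: 28 acid PMB ether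
Product: 29 target acid (CNP0138726.1)
Conditions: DDQ, CH2Cl2/pH 7 aqueous buffer, 0 °C
Reagents that add atoms: none
Why: Oxidative PMB ether cleavage by DDQ (benzylic hydride abstraction, hydrolysis of the oxocarbenium ion) is neutral, and acetyl migration from O3 to O19 is not possible because the two groups are trans-diaxial on ring A.

**Compound list**

1 | (S)-(+)-carvone | CC(=C)[C@H]1CC=C(C)C(=O)C1 | starting material
2 | trans-6-methylcarvone (C4 methyl trans to C3 isopropenyl) | CC(=C)[C@H]1CC=C(C)C(=O)[C@@H]1C | intermediate
3 | quaternary enone (C5 ketone; C4 methyl cis and CH2OPMB trans to C3 isopropenyl) | CC(=C)[C@H]1CC=C(C)C(=O)[C@]1(C)COCc2ccc(OC)cc2 | intermediate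
4 | methoxy hydroperoxide (C3 bears C(CH3)(OCH3)OOH; both epimers at that carbon; not isolated) | COC(C)(OO)[C@H]1CC=C(C)C(=O)[C@]1(C)COCc2ccc(OC)cc2 | intermediate
5 | C3 acetate of 6 (not isolated) | CC(=O)O[C@H]1CC=C(C)C(=O)[C@]1(C)COCc2ccc(OC)cc2 | intermediate
6 | hydroxy enone (C3–OH trans to C19) | O[C@H]1CC=C(C)C(=O)[C@]1(C)COCc2ccc(OC)cc2 | intermediate
7 | C3 tert-butyldimethylsilyl ether of 6 | CC(C)(C)[Si](C)(C)O[C@H]1CC=C(C)C(=O)[C@]1(C)COCc2ccc(OC)cc2 | intermediate
8 | epoxy ketone (C1–C10 epoxide anti to C3–OSi; C5 ketone) | CC(C)(C)[Si](C)(C)O[C@H]1C[C@@H]2O[C@]2(C)C(=O)[C@]1(C)COCc3ccc(OC)cc3 | intermediate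
9 | allylic alcohol (C1–OH trans to C3–OSi; C5=C10 olefin) | CC(C)(C)[Si](C)(C)O[C@H]1C[C@H](O)C(C)=C[C@]1(C)COCc2ccc(OC)cc2 | intermediate
10 | transposed enone (C1 ketone; C10=C5 olefin) | CC(C)(C)[Si](C)(C)O[C@H]1CC(=O)C(C)=C[C@]1(C)COCc2ccc(OC)cc2 | intermediate
11 | trimethylsilyl enol ether (C1=C10; C5 allyl trans to C3–OSi and cis to C19; not isolated) | CC(C)(C)[Si](C)(C)O[C@H]1CC(O[Si](C)(C)C)=C(C)[C@H](CC=C)[C@]1(C)COCc2ccc(OC)cc2 | intermediate
12 | lithium enolate corresponding to 11 (not isolated) | CC(C)(C)[Si](C)(C)O[C@H]1CC(O[Li])=C(C)[C@H](CC=C)[C@]1(C)COCc2ccc(OC)cc2 | intermediate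
13 | enol triflate (C1–OTf; C1=C10) | CC(C)(C)[Si](C)(C)O[C@H]1CC(OS(=O)(=O)C(F)(F)F)=C(C)[C@H](CC=C)[C@]1(C)COCc2ccc(OC)cc2 | intermediate
14 | alkenyl iodide (C1–I; C1=C10) | CC(C)(C)[Si](C)(C)O[C@H]1CC(I)=C(C)[C@H](CC=C)[C@]1(C)COCc2ccc(OC)cc2 | intermediate
15 | (R)-(+)-citronellic acid, (3R)-3,7-dimethyloct-6-enoic acid | CC(C)=CCC[C@@H](C)CC(=O)O | starting material
16 | tert-butyl (3R)-3,7-dimethyloct-6-enoate | CC(C)=CCC[C@@H](C)CC(=O)OC(C)(C)C | intermediate
17 | tert-butyl (3R)-3-methyl-6-oxohexanoate | O=CCC[C@@H](C)CC(=O)OC(C)(C)C | intermediate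
18 | 8-tert-butyl 1-methyl (2Z,6R)-2,6-dimethyloct-2-enedioate | COC(=O)/C(C)=C\CC[C@@H](C)CC(=O)OC(C)(C)C | intermediate
19 | tert-butyl (3R,6Z)-8-hydroxy-3,7-dimethyloct-6-enoate | OC/C(C)=C\CC[C@@H](C)CC(=O)OC(C)(C)C | intermediate
20 | allyl enol ether (ring A C1=C10 enol ether O-linked to the (Z)-allylic CH2 of the side chain) | CC(C)(C)[Si](C)(C)O[C@H]1CC(OC/C(C)=C\CC[C@@H](C)CC(=O)OC(C)(C)C)=C(C)[C@H](CC=C)[C@]1(C)COCc2ccc(OC)cc2 | intermediate
21 | Claisen ketone (C1 ketone; C10 carries methyl and the C9 methine with isopropenyl and side chain; not isolated) | CC(C)(C)[Si](C)(C)O[C@H]1CC(=O)[C@@](C)([C@H](CC[C@@H](C)CC(=O)OC(C)(C)C)C(C)=C)[C@H](CC=C)[C@]1(C)COCc2ccc(OC)cc2 | intermediate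
22 | bicyclic ketone (trans-decalin; tert-butyl 1-oxo-3-silyloxy-19-PMB-oxy-labd-7-en-15-oate, target configuration at C3, C4, C5, C9, C10, C13) | CC(C)(C)[Si](C)(C)O[C@H]1CC(=O)[C@]2(C)[C@H](CC=C(C)[C@H]2CC[C@@H](C)CC(=O)OC(C)(C)C)[C@]1(C)COCc3ccc(OC)cc3 | intermediate
23 | C1 tosylhydrazone of 22 (not isolated) | CC(C)(C)[Si](C)(C)O[C@H]1CC(=NNS(=O)(=O)c3ccc(C)cc3)[C@]2(C)[C@H](CC=C(C)[C@H]2CC[C@@H](C)CC(=O)OC(C)(C)C)[C@]1(C)COCc4ccc(OC)cc4 | intermediate
24 | deoxygenated ester (tert-butyl 3-silyloxy-19-PMB-oxy-labd-7-en-15-oate, target configuration) | CC(C)(C)[Si](C)(C)O[C@H]1CC[C@]2(C)[C@H](CC=C(C)[C@H]2CC[C@@H](C)CC(=O)OC(C)(C)C)[C@]1(C)COCc3ccc(OC)cc3 | intermediate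
25 | C3 alcohol (axial OH, trans to C19 and to the C10 methyl) | O[C@H]1CC[C@]2(C)[C@H](CC=C(C)[C@H]2CC[C@@H](C)CC(=O)OC(C)(C)C)[C@]1(C)COCc3ccc(OC)cc3 | intermediate
26 | C3 acetate | CC(=O)O[C@H]1CC[C@]2(C)[C@H](CC=C(C)[C@H]2CC[C@@H](C)CC(=O)OC(C)(C)C)[C@]1(C)COCc3ccc(OC)cc3 | intermediate
27 | trimethylsilyl ester of 28 (not isolated) | CC(=O)O[C@H]1CC[C@]2(C)[C@H](CC=C(C)[C@H]2CC[C@@H](C)CC(=O)O[Si](C)(C)C)[C@]1(C)COCc3ccc(OC)cc3 | intermediate
28 | 3-acetoxy-19-(4-methoxybenzyloxy)labd-7-en-15-oic acid (target configuration) | CC(=O)O[C@H]1CC[C@]2(C)[C@H](CC=C(C)[C@H]2CC[C@@H](C)CC(=O)O)[C@]1(C)COCc3ccc(OC)cc3 | intermediate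
29 | CNP0138726.1, 3-acetoxy-19-hydroxylabd-7-en-15-oic acid (C3–OAc trans to C19 and to the C10 methyl; trans-decalin; H5 and H9 cis) | CC(=O)O[C@H]1CC[C@]2(C)[C@H](CC=C(C)[C@H]2CC[C@@H](C)CC(=O)O)[C@]1(C)CO | target

**Count**

Total step count: 20. Longest linear sequence: 16 steps (steps 1–9 and 14–20); steps 10–13 prepare the side chain.

**Steps most likely to fail**

Step 6. Hydrazone formation at the C5 carbonyl, which is flanked by quaternary C4 and the fully substituted epoxide carbon C10, may be so slow that hydrazine opens the epoxide instead. The fallback sets out from 7. Luche reduction (NaBH4, CeCl3·7H2O, MeOH, −40 °C) should give the C5 allylic alcohol F1. A perrhenate-catalysed 1,3-transposition of this allylic alcohol (Ph3SiOReO3, Et2O, 0 °C), driven by relief of the congestion at C5, should move the hydroxyl suprafacially to C1 and give the C1 epimer of 9, F2. Dess–Martin oxidation as in step 7 then returns to the route at 10.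

Step 14. Oxidative addition and alkoxide exchange at the tetrasubstituted alkenyl iodide may be slower than protodeiodination, so the ether may not form. The fallback sets out from 13. Miyaura borylation (B2pin2, PdCl2(PPh3)2, PPh3, KOPh, toluene, 50 °C) should give the alkenyl pinacol boronate F3. An oxidative Chan–Lam-type coupling with 19 (Cu(OAc)2, Et3N, 4 Å sieves, air, CH2Cl2, rt) then forms the same C1–O bond from the nucleophilic boron partner at room temperature and returns to the route at 20.

Step 15. The ruthenium carbene formed at the allyl terminus may isomerise that olefin or decompose before it engages the hindered 1,1-disubstituted olefin next to C9 and C10, so that ring closure stalls. The fallback sets out from 21, isolated by running the thermal stage alone. Its C1 carbonyl is removed as in step 16 through the tosylhydrazone F4 to give the diene F5. Both olefins are cleaved by ozonolysis (O3, CH2Cl2, −78 °C; PPh3) to the keto aldehyde F6. An intramolecular McMurry coupling of the C7 aldehyde with the C8 methyl ketone (TiCl3(DME)1.5, Zn–Cu, DME, reflux) then forms the same C7=C8 bond by reductive carbonyl coupling and returns to the route at 24.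

**Further compounds**

F1 | step 6 | C5 allylic alcohol from 1,2-reduction of 7 (OH expected cis to the C4 methyl) | CC(C)(C)[Si](C)(C)O[C@H]1CC=C(C)[C@@H](O)[C@]1(C)COCc2ccc(OC)cc2
F2 | step 6 | C1 epimer of 9 (C1–OH cis to C3–OSi) | CC(C)(C)[Si](C)(C)O[C@H]1C[C@@H](O)C(C)=C[C@]1(C)COCc2ccc(OC)cc2
F3 | step 14 | alkenyl pinacol boronate (boron on C1; C1=C10) | CC(C)(C)[Si](C)(C)O[C@H]1CC(B2OC(C)(C)C(C)(C)O2)=C(C)[C@H](CC=C)[C@]1(C)COCc3ccc(OC)cc3
F4 | step 15 | C1 tosylhydrazone of 21 | CC(C)(C)[Si](C)(C)O[C@H]1CC(=NNS(=O)(=O)c2ccc(C)cc2)[C@@](C)([C@H](CC[C@@H](C)CC(=O)OC(C)(C)C)C(C)=C)[C@H](CC=C)[C@]1(C)COCc3ccc(OC)cc3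
F5 | step 15 | monocyclic diene without the C1 oxygen | CC(C)(C)[Si](C)(C)O[C@H]1CC[C@@](C)([C@H](CC[C@@H](C)CC(=O)OC(C)(C)C)C(C)=C)[C@H](CC=C)[C@]1(C)COCc2ccc(OC)cc2
F6 | step 15 | keto aldehyde (C7 aldehyde on C6; C8 methyl ketone on C9) | CC(C)(C)[Si](C)(C)O[C@H]1CC[C@@](C)([C@H](CC[C@@H](C)CC(=O)OC(C)(C)C)C(C)=O)[C@H](CC=O)[C@]1(C)COCc2ccc(OC)cc2
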